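**Plan**
1. Retrosynthesis: the dioxane is cut at C3–O2' (ketal exchange) and C4–O3' (aryl ether). This gives an upper 4-hydroxy-3,3-dimethoxy-tetrahydrophenanthren-2-one and a lower 3'-bromo-2'-oxygenated phenanthrene. Ring C of the upper half is then cut at C1–C10a and C4–C4a, and the lower half at C9'–C10' and C4a'–C4b'.
2. Enabling feature: in ring C the carbonyl-level C4 sits on C4a and the α-keto carbon C1 on the neighbouring C10a, with the C2 carbonyl and the ketal carbon C3 between them. That is the pattern left when a C4a–C10a naphthalyne inserts into a C–C(=O) bond of 2,2-dimethoxycyclobutane-1,3-dione.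
3. Upper half, forward: Friedel–Crafts closure gives the naphthalene-1,3-diol (rings A and B), which is converted into an ortho-silyl triflate. Aryne insertion then builds ring C, and C1 is dimethylated.
4. Lower half, forward: Suzuki biaryl coupling, amide-directed remote metalation to close the middle ring, O-methylation, and directed bromination at C3'.
5. Union: palladium C–O coupling forms C4–O3', acid closes the dioxane at C3–O2', and the last phenol is freed.
6. Stereochemistry: C4 (S) comes from Noyori transfer hydrogenation with the (R,R) catalyst. C3 (S) follows from C4, because the tethered phenol can close only to the cis-fused dioxane.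

Key step: step 11

Remark: unprimed locants refer to the upper tetrahydrophenanthrenone and primed locants to the lower phenanthrene; 2-(3-methoxy-4-methylphenyl)acetic acid is taken to be purchasable (otherwise it follows from the corresponding benzaldehyde by one-carbon homologation).

**Upper naphthalene and aryne precursor**

Step 1
Reactants: 1 2-(3-methoxy-4-methylphenyl)acetic acid
Product: 3 ethyl 4-(3-methoxy-4-methylphenyl)-3-oxobutanoate, via acyl imidazolide 2 (not isolated)
Conditions: CDI, THF, rt; then KO2CCH2CO2Et, MgCl2, Et3N, MeCN, rt to 45 °C; 1 M HCl work-up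
Reagents that add atoms: potassium ethyl malonate, CCOC(=O)CC(=O)[O-].[K+]
Why: C-acylation of the magnesium malonate half-ester by the acyl imidazolide with loss of CO2 (Masamune-type acylation) is the standard one-flask route from an arylacetic acid to its β-keto ester.

Step 2
Reactants: 3 ethyl 4-(3-methoxy-4-methylphenyl)-3-oxobutanoate
Product: 4 6-methoxy-7-methylnaphthalene-1,3-diol
Conditions: conc. H2SO4, 0 °C to rt; ice quench
Reagents that add atoms: none
Why: intramolecular Friedel–Crafts acylation by the ester carbonyl para to the methoxy group (the position between side chain and OMe is hindered), followed by enolisation, should give the naphthoresorcinol as is usual for 4-aryl-3-oxobutanoates.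

Step 3
Reactants: 4 6-methoxy-7-methylnaphthalene-1,3-diol
Product: 5 6-methoxy-7-methyl-3-[(triisopropylsilyl)oxy]naphthalen-1-ol
Conditions: i-Pr3SiCl (1.05 equiv), imidazole, DMF, −20 to 0 °C
Reagents that add atoms: chlorotri(propan-2-yl)silane, CC(C)[Si](Cl)(C(C)C)C(C)C
Why: in this silyl ether formation the bulky chlorosilane should take the β-hydroxyl at C3, because the α-hydroxyl at C1 is shielded by the peri hydrogen H8.

Step 4
Reactants: 5 6-methoxy-7-methyl-3-[(triisopropylsilyl)oxy]naphthalen-1-ol
Product: 6 {[7-methoxy-4-(methoxymethoxy)-6-methylnaphthalen-2-yl]oxy}tri(propan-2-yl)silane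
Conditions: MeOCH2Cl, i-Pr2NEt, CH2Cl2, 0 °C to rt
Reagents that add atoms: chloromethyl methyl ether, COCCl
Why: O-alkylation of the remaining phenol (MOM ether formation) under amine base leaves the silyl ether untouched.

Step 5
Reactants: 6 {[7-methoxy-4-(methoxymethoxy)-6-methylnaphthalen-2-yl]oxy}tri(propan-2-yl)silane
Product: 7 7-methoxy-4-(methoxymethoxy)-6-methylnaphthalen-2-ol
Conditions: Bu4NF, AcOH, THF, 0 °C
Reagents that add atoms: none
Why: fluoride cleavage of the aryl silyl ether, buffered with acetic acid, frees the 2-naphthol without touching the MOM acetal.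

Step 6
Reactants: 7 7-methoxy-4-(methoxymethoxy)-6-methylnaphthalen-2-ol
Product: 8 1-bromo-7-methoxy-4-(methoxymethoxy)-6-methylnaphthalen-2-ol
Conditions: NBS, MeCN, −20 °C
Reagents that add atoms: N-bromosuccinimide, O=C1CCC(=O)N1Br
Why: electrophilic bromination of a 2-naphthol goes to the α-carbon C1, here ortho to the hydroxyl and para to the MOM ether.

Step 7
Reactants: 8 1-bromo-7-methoxy-4-(methoxymethoxy)-6-methylnaphthalen-2-ol
Product: 11 7-methoxy-4-(methoxymethoxy)-6-methyl-1-(trimethylsilyl)naphthalen-2-yl trifluoromethanesulfonate, via trimethylsilyl ether 9 (not isolated), via lithium 1-silyl-2-naphtholate 10 (not isolated)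
Conditions: (Me3Si)2NH, THF, 65 °C, evaporate; n-BuLi, THF, −78 °C; Tf2O, −78 °C
Reagents that add atoms: hexamethyldisilazane, C[Si](C)(C)N[Si](C)(C)C; trifluoromethanesulfonic anhydride, O=S(=O)(OS(=O)(=O)C(F)(F)F)C(F)(F)F
Why: O-silylation, bromine–lithium exchange with 1,3 O-to-C silyl shift (retro-Brook rearrangement) and triflation of the resulting naphtholate is the standard preparation of ortho-silylaryl triflates from ortho-bromophenols.

**Dione partner**

Step 8
Reactants: 12 dimethyl squarate
Product: 14 3-methoxycyclobut-3-ene-1,2-dione, via hydroxycyclobutenone 13 (not isolated)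
Conditions: LiAlH(Ot-Bu)3, THF, −78 °C; then conc. HCl (cat.), CH2Cl2, rt
Reagents that add atoms: none
Why: 1,2-hydride addition to one squarate carbonyl and acid-promoted loss of methanol from the hydroxy enol ether is the known reduction of dialkyl squarates to alkyl semisquarates.

Step 9
Reactants: 14 3-methoxycyclobut-3-ene-1,2-dione
Product: 15 3,4,4-trimethoxycyclobut-2-en-1-one
Conditions: MeOSiMe3, Me3SiOTf (cat.), CH2Cl2, −78 to 0 °C
Reagents that add atoms: methoxytrimethylsilane, CO[Si](C)(C)C
Why: silyl-transfer ketalisation, as used for squarate monoketals, should take the C2 carbonyl next to the methoxy-bearing carbon, which is ketone-like, whereas the C1 carbonyl is a vinylogous ester and less electrophilic.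

Step 10
Reactants: 15 3,4,4-trimethoxycyclobut-2-en-1-one
Product: 16 3-hydroxy-4,4-dimethoxycyclobut-2-en-1-one (the enol of 2,2-dimethoxycyclobutane-1,3-dione)
Conditions: LiOH, THF/H2O, 0 °C; then 1 M HCl to pH 2 at 0 °C, EtOAc extraction, used at once
Reagents that add atoms: lithium hydroxide, [Li+].[OH-]
Why: addition–elimination of hydroxide at the β-carbon (saponification of the vinylogous ester) and acidification free the vinylogous acid, while the ketal, flanked by a carbonyl and the enol carbon, should resist the brief acid contact.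

**Key step and elaboration of the upper half**

Step 11
Reactants: 11 7-methoxy-4-(methoxymethoxy)-6-methyl-1-(trimethylsilyl)naphthalen-2-yl trifluoromethanesulfonate; 16 3-hydroxy-4,4-dimethoxycyclobut-2-en-1-one
Product: 19 3,3,6-trimethoxy-9-(methoxymethoxy)-7-methylphenanthrene-2,4(1H,3H)-dione, via 1,2-naphthalyne 17 (not isolated), via caesium benzocyclobutenoxide 18 (not isolated)
Conditions: 16 (2 equiv), CsF (4 equiv), MeCN, 70 °C
Reagents that add atoms: none
Why: Proposed new method: fluoride removes the silyl group and triflate leaves to give the C4a–C10a aryne 17, the carbon of the caesium enolate of 16 adds at C10a, the aryl anion at C4a closes onto the adjacent carbonyl (4-exo-trig) to give the doubly four-membered alkoxide 18, and retro-aldol cleavage of the old four-ring C–C bond opens both small rings into ring C with the C1–C10a and C4–C4a bonds formed. The closest known chemistry is aryne acyl-alkylation, the insertion of arynes into the C–C bond of β-keto esters and cyclic β-dicarbonyl compounds with two-carbon ring expansion; a cyclobutane-1,3-dione has not been used, and release of aryne and cyclobutane strain is what should carry its weakly nucleophilic, delocalised enolate through. Ring C therefore closes by ring expansion (a net 4+2 annulation) and not by a separate cyclisation, and no stereocentre arises because C3 carries two methoxy groups. The step needs C-attack at C10a and not at C4a: the peri hydrogen H5 shields C4a and nucleophiles generally add to 1,2-naphthalynes at the β-carbon, while the 9-OMOM group is meta to C10a and exerts only a small inductive bias. The dione is symmetrical about its CH carbon, so either carbonyl leads to 19.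

Step 12
Reactants: 19 3,3,6-trimethoxy-9-(methoxymethoxy)-7-methylphenanthrene-2,4(1H,3H)-dione
Product: 20 3,3,6-trimethoxy-9-(methoxymethoxy)-1,1,7-trimethylphenanthrene-2,4(1H,3H)-dione
Conditions: NaH (2.5 equiv), MeI (excess), THF, 0 °C to rt
Reagents that add atoms: iodomethane, CI
Why: exhaustive enolate C-alkylation of the benzylic α-keto methylene C1 (as in the gem-dimethylation of 2-tetralones), with NaH chosen over an alkoxide so that the non-enolisable 2,4-dione is not opened by retro-Claisen attack.

Step 13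
Reactants: 20 3,3,6-trimethoxy-9-(methoxymethoxy)-1,1,7-trimethylphenanthrene-2,4(1H,3H)-dione
Product: 21 9-hydroxy-3,3,6-trimethoxy-1,1,7-trimethylphenanthrene-2,4(1H,3H)-dione
Conditions: HCl (3 M in MeOH), THF, 40 °C
Reagents that add atoms: none
Why: acid-catalysed acetal exchange removes the aryl MOM ether, while the C3 ketal, flanked by two carbonyl groups, should not ionise.

Step 14
Reactants: 21 9-hydroxy-3,3,6-trimethoxy-1,1,7-trimethylphenanthrene-2,4(1H,3H)-dione
Product: 22 3,3,6-trimethoxy-1,1,7-trimethyl-2,4-dioxo-1,2,3,4-tetrahydrophenanthren-9-yl pivalate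
Conditions: t-BuCOCl, Et3N, DMAP (cat.), CH2Cl2, 0 °C to rt
Reagents that add atoms: pivaloyl chloride, CC(C)(C)C(=O)Cl
Why: O-acylation turns the oxygen para to C4a from a strong into a weak donor, which is meant to hold the later C4–O bond against benzylic ionisation in acid, and the hindered ester should survive the basic coupling.

Step 15
Reactants: 22 3,3,6-trimethoxy-1,1,7-trimethyl-2,4-dioxo-1,2,3,4-tetrahydrophenanthren-9-yl pivalate
Product: 23 (4S)-4-hydroxy-3,3,6-trimethoxy-1,1,7-trimethyl-2-oxo-1,2,3,4-tetrahydrophenanthren-9-yl pivalate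
Conditions: RuCl(p-cymene)[(R,R)-TsDPEN] (2 mol %), HCO2H/Et3N (5:2), DMF, 40 °C
Reagents that add atoms: none
Why: Noyori asymmetric transfer hydrogenation reduces the aryl ketone C4 and leaves the C2 ketone, which lies between two quaternary carbons; with the (R,R) catalyst the usual aryl/alkyl model, with C3 in the alkyl position, should give the 4S carbinol.

**Lower phenanthrene**

Step 16
Reactants: 24 4-bromo-2-methylphenol
Product: 25 4-bromo-1-(tert-butoxy)-2-methylbenzene
Conditions: isobutylene, TfOH (cat.), CH2Cl2, −78 °C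
Reagents that add atoms: 2-methylprop-1-ene, C=C(C)C
Why: acid-catalysed addition of the phenol to isobutylene gives the aryl tert-butyl ether, a group that does not direct lithiation and is later removed by acid.

Step 17
Reactants: 25 4-bromo-1-(tert-butoxy)-2-methylbenzene
Product: 27 4-(tert-butoxy)-N,N-diethyl-3-methylbenzamide, via aryllithium 26 (not isolated)
Conditions: n-BuLi, THF, −78 °C; then Et2NCOCl, −78 °C to rt
Reagents that add atoms: diethylcarbamoyl chloride, CCN(CC)C(=O)Cl
Why: bromine–lithium exchange and acylation of the aryllithium with the carbamoyl chloride is a routine entry to N,N-diethylbenzamides.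

Step 18
Reactants: 27 4-(tert-butoxy)-N,N-diethyl-3-methylbenzamide
Product: 29 4-(tert-butoxy)-N,N-diethyl-5-methyl-2-(4,4,5,5-tetramethyl-1,3,2-dioxaborolan-2-yl)benzamide, via ortho-lithiated amide 28 (not isolated)
Conditions: s-BuLi, TMEDA, THF, −78 °C; then i-PrOBpin; aq. NH4Cl
Reagents that add atoms: 2-isopropoxy-4,4,5,5-tetramethyl-1,3,2-dioxaborolane, CC(C)OB1OC(C)(C)C(C)(C)O1
Why: amide-directed ortho-metalation should occur at the open ortho position (the other lies between the amide and the methyl group), and borylation of the aryllithium gives the pinacol boronate.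

Step 19
Reactants: 30 4-bromo-2,3-dimethylphenol
Product: 31 1-bromo-4-(methoxymethoxy)-2,3-dimethylbenzene
Conditions: MeOCH2Cl, i-Pr2NEt, CH2Cl2, 0 °C to rt
Reagents that add atoms: chloromethyl methyl ether, COCCl
Why: MOM ether formation protects the phenol and provides the directing group for the later ortho-lithiation.

Step 20
Reactants: 29 4-(tert-butoxy)-N,N-diethyl-5-methyl-2-(4,4,5,5-tetramethyl-1,3,2-dioxaborolan-2-yl)benzamide; 31 1-bromo-4-(methoxymethoxy)-2,3-dimethylbenzene
Product: 32 5-(tert-butoxy)-N,N-diethyl-4'-(methoxymethoxy)-2',3',4-trimethyl-[1,1'-biphenyl]-2-carboxamide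
Conditions: Pd(dppf)Cl2 (5 mol %), K3PO4, 1,4-dioxane/H2O, 90 °C
Reagents that add atoms: none
Why: Suzuki–Miyaura coupling of an ortho-amido aryl boronate with an aryl bromide to a di-ortho-substituted biaryl is well within the scope of the reaction.

Step 21
Reactants: 32 5-(tert-butoxy)-N,N-diethyl-4'-(methoxymethoxy)-2',3',4-trimethyl-[1,1'-biphenyl]-2-carboxamide
Product: 33 6-(tert-butoxy)-2-(methoxymethoxy)-1,7-dimethylphenanthren-9-ol
Conditions: LiN(i-Pr)2 (3 equiv), THF, 0 °C to rt; aq. NH4Cl
Reagents that add atoms: none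
Why: directed remote metalation, in which amide-bound lithium amide deprotonates the 2'-methyl group and the benzyl anion acylates on the diethylamide, is the established route from such biaryl amides to 9-phenanthrols.

Step 22
Reactants: 33 6-(tert-butoxy)-2-(methoxymethoxy)-1,7-dimethylphenanthren-9-ol
Product: 34 6-(tert-butoxy)-9-methoxy-2-(methoxymethoxy)-1,7-dimethylphenanthrene
Conditions: MeI, K2CO3, acetone, 50 °C
Reagents that add atoms: iodomethane, CI
Why: Williamson O-methylation of the phenanthrol fixes the 9'-methoxy group while the other two oxygens carry acid-labile groups.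

Step 23
Reactants: 34 6-(tert-butoxy)-9-methoxy-2-(methoxymethoxy)-1,7-dimethylphenanthrene
Product: 36 3-bromo-6-(tert-butoxy)-9-methoxy-2-(methoxymethoxy)-1,7-dimethylphenanthrene, via 3-lithiophenanthrene 35 (not isolated)
Conditions: n-BuLi, TMEDA, THF, −78 to 0 °C; then BrCCl2CCl2Br, −78 °C
Reagents that add atoms: 1,2-dibromo-1,1,2,2-tetrachloroethane, ClC(Cl)(Br)C(Cl)(Cl)Br
Why: directed ortho-metalation by the chelating MOM ether (a stronger director than the 9'-methoxy group, the tert-butoxy group not directing) should lithiate C3', its only free ortho position, and bromine transfer gives the bromide; electrophilic bromination is avoided because it would attack C10'.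

**Union and end game**

Step 24
Reactants: 23 (4S)-4-hydroxy-3,3,6-trimethoxy-1,1,7-trimethyl-2-oxo-1,2,3,4-tetrahydrophenanthren-9-yl pivalate; 36 3-bromo-6-(tert-butoxy)-9-methoxy-2-(methoxymethoxy)-1,7-dimethylphenanthrene
Product: 37 (4S)-4-{[6-(tert-butoxy)-9-methoxy-2-(methoxymethoxy)-1,7-dimethylphenanthren-3-yl]oxy}-3,3,6-trimethoxy-1,1,7-trimethyl-2-oxo-1,2,3,4-tetrahydrophenanthren-9-yl pivalate
Conditions: [Pd(allyl)Cl]2 (2.5 mol %), RockPhos (6 mol %), Cs2CO3, toluene, 90 °C
Reagents that add atoms: none
Why: Buchwald–Hartwig-type C–O coupling of a secondary alcohol with an ortho-substituted aryl bromide, in which the bulky biaryl phosphine favours C–O reductive elimination over β-hydride elimination; the C4–O bond is not broken, so the configuration should be kept.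

Step 25
Reactants: 37 (4S)-4-{[6-(tert-butoxy)-9-methoxy-2-(methoxymethoxy)-1,7-dimethylphenanthren-3-yl]oxy}-3,3,6-trimethoxy-1,1,7-trimethyl-2-oxo-1,2,3,4-tetrahydrophenanthren-9-yl pivalate
Product: 39 actephilol C 9-O-pivalate (3S,4S; cis-fused dioxane with O2' on C3 and O3' on C4; 6'-OH free), via diphenol 38 (not isolated)
Conditions: HCl (4 M in 1,4-dioxane), CH2Cl2, 0 °C to rt; evaporate; TfOH (5 mol %), 5 Å MS, CH2Cl2, −20 to 0 °C
Reagents that add atoms: none
Why: acidolysis of the aryl MOM and tert-butyl ethers is followed by acid-catalysed intramolecular ketal exchange (6-exo attack of the 2'-OH on the C3 oxocarbenium); because the peri hydrogen H5 holds the C4 aryloxy group pseudoaxial, the phenol can reach C3 only from the face of O4, which should give the cis-fused dioxane with C3 as S and OMe cis to H4, while the pivalate slows ionisation at C4.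

Step 26
Reactants: 39 actephilol C 9-O-pivalate
Product: 40 actephilol C, (3S,4S)
Conditions: K2CO3 (20 mol %), MeOH/THF, 0 °C; AcOH quench
Reagents that add atoms: none
Why: base-catalysed transesterification removes the aryl pivalate; C2 has no α-hydrogen and the mixed ketal is stable to base, and the short, cold exposure limits reversible opening at C4 through the 9-phenoxide.

**Compound list**
1 | 2-(3-methoxy-4-methylphenyl)acetic acid | COc1cc(CC(=O)O)ccc1C | starting material
2 | 1-(1H-imidazol-1-yl)-2-(3-methoxy-4-methylphenyl)ethan-1-one (acyl imidazolide) | COc1cc(CC(=O)n2ccnc2)ccc1C | intermediate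
3 | ethyl 4-(3-methoxy-4-methylphenyl)-3-oxobutanoate | CCOC(=O)CC(=O)Cc1ccc(C)c(OC)c1 | intermediate
4 | 6-methoxy-7-methylnaphthalene-1,3-diol | COc1cc2cc(O)cc(O)c2cc1C | intermediate
5 | 6-methoxy-7-methyl-3-[(triisopropylsilyl)oxy]naphthalen-1-ol | COc1cc2cc(O[Si](C(C)C)(C(C)C)C(C)C)cc(O)c2cc1C | intermediate
6 | {[7-methoxy-4-(methoxymethoxy)-6-methylnaphthalen-2-yl]oxy}tri(propan-2-yl)silane | COCOc1cc(O[Si](C(C)C)(C(C)C)C(C)C)cc2cc(OC)c(C)cc12 | intermediate
7 | 7-methoxy-4-(methoxymethoxy)-6-methylnaphthalen-2-ol | COCOc1cc(O)cc2cc(OC)c(C)cc12 | intermediate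
8 | 1-bromo-7-methoxy-4-(methoxymethoxy)-6-methylnaphthalen-2-ol | COCOc1cc(O)c(Br)c2cc(OC)c(C)cc12 | intermediate
9 | {[1-bromo-7-methoxy-4-(methoxymethoxy)-6-methylnaphthalen-2-yl]oxy}trimethylsilane | COCOc1cc(O[Si](C)(C)C)c(Br)c2cc(OC)c(C)cc12 | intermediate
10 | lithium 7-methoxy-4-(methoxymethoxy)-6-methyl-1-(trimethylsilyl)naphthalen-2-olate | COCOc1cc([O-])c([Si](C)(C)C)c2cc(OC)c(C)cc12.[Li+] | intermediate
11 | 7-methoxy-4-(methoxymethoxy)-6-methyl-1-(trimethylsilyl)naphthalen-2-yl trifluoromethanesulfonate | COc1cc2c(c(OS(=O)(=O)C(F)(F)F)cc(OCOC)c2cc1C)[Si](C)(C)C | intermediate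
12 | dimethyl squarate (3,4-dimethoxycyclobut-3-ene-1,2-dione) | COC1=C(OC)C(=O)C1=O | starting material
13 | 4-hydroxy-2,3-dimethoxycyclobut-2-en-1-one | COC1=C(OC)C(O)C1=O | intermediate
14 | 3-methoxycyclobut-3-ene-1,2-dione | COC1=CC(=O)C1=O | intermediate
15 | 3,4,4-trimethoxycyclobut-2-en-1-one | COC1=CC(=O)C1(OC)OC | intermediate
16 | 3-hydroxy-4,4-dimethoxycyclobut-2-en-1-one (enol of 2,2-dimethoxycyclobutane-1,3-dione) | COC1(OC)C(=O)C=C1O | intermediate
17 | 7-methoxy-4-(methoxymethoxy)-6-methyl-1,2-didehydronaphthalene (1,2-naphthalyne) | COCOC1=CC#CC2=C1C=C(C)C(OC)=C2 | intermediate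
18 | caesium benzocyclobutenoxide from 17 and the enolate of 16 (C10a bonded to the dione CH, C4a to the former carbonyl carbon as alkoxide; racemic, cis ring fusion) | COCOc1cc2C3C(=O)C(OC)(OC)C3([O-])c2c2cc(OC)c(C)cc12.[Cs+] | intermediate
19 | 3,3,6-trimethoxy-9-(methoxymethoxy)-7-methylphenanthrene-2,4(1H,3H)-dione | COc1cc2c3c(cc(OCOC)c2cc1C)CC(=O)C(OC)(OC)C3=O | intermediate
20 | 3,3,6-trimethoxy-9-(methoxymethoxy)-1,1,7-trimethylphenanthrene-2,4(1H,3H)-dione | COc1cc2c3c(cc(OCOC)c2cc1C)C(C)(C)C(=O)C(OC)(OC)C3=O | intermediate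
21 | 9-hydroxy-3,3,6-trimethoxy-1,1,7-trimethylphenanthrene-2,4(1H,3H)-dione | COc1cc2c3c(cc(O)c2cc1C)C(C)(C)C(=O)C(OC)(OC)C3=O | intermediate
22 | 3,3,6-trimethoxy-1,1,7-trimethyl-2,4-dioxo-1,2,3,4-tetrahydrophenanthren-9-yl pivalate | COc1cc2c3c(cc(OC(=O)C(C)(C)C)c2cc1C)C(C)(C)C(=O)C(OC)(OC)C3=O | intermediate
23 | (4S)-4-hydroxy-3,3,6-trimethoxy-1,1,7-trimethyl-2-oxo-1,2,3,4-tetrahydrophenanthren-9-yl pivalate | COc1cc2c3c(cc(OC(=O)C(C)(C)C)c2cc1C)C(C)(C)C(=O)C(OC)(OC)[C@H]3O | intermediate
24 | 4-bromo-2-methylphenol | Cc1cc(Br)ccc1O | starting material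
25 | 4-bromo-1-(tert-butoxy)-2-methylbenzene | Cc1cc(Br)ccc1OC(C)(C)C | intermediate
26 | [4-(tert-butoxy)-3-methylphenyl]lithium | [Li]c1ccc(OC(C)(C)C)c(C)c1 | intermediate
27 | 4-(tert-butoxy)-N,N-diethyl-3-methylbenzamide | CCN(CC)C(=O)c1ccc(OC(C)(C)C)c(C)c1 | intermediate
28 | [5-(tert-butoxy)-2-(diethylcarbamoyl)-4-methylphenyl]lithium | CCN(CC)C(=O)c1cc(C)c(OC(C)(C)C)cc1[Li] | intermediate
29 | 4-(tert-butoxy)-N,N-diethyl-5-methyl-2-(4,4,5,5-tetramethyl-1,3,2-dioxaborolan-2-yl)benzamide | CCN(CC)C(=O)c1cc(C)c(OC(C)(C)C)cc1B1OC(C)(C)C(C)(C)O1 | intermediate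
30 | 4-bromo-2,3-dimethylphenol | Cc1c(O)ccc(Br)c1C | starting material
31 | 1-bromo-4-(methoxymethoxy)-2,3-dimethylbenzene | COCOc1ccc(Br)c(C)c1C | intermediate
32 | 5-(tert-butoxy)-N,N-diethyl-4'-(methoxymethoxy)-2',3',4-trimethyl-[1,1'-biphenyl]-2-carboxamide | CCN(CC)C(=O)c1cc(C)c(OC(C)(C)C)cc1-c1ccc(OCOC)c(C)c1C | intermediate
33 | 6-(tert-butoxy)-2-(methoxymethoxy)-1,7-dimethylphenanthren-9-ol | COCOc1ccc2c(c1C)cc(O)c1cc(C)c(OC(C)(C)C)cc12 | intermediate
34 | 6-(tert-butoxy)-9-methoxy-2-(methoxymethoxy)-1,7-dimethylphenanthrene | COCOc1ccc2c(c1C)cc(OC)c1cc(C)c(OC(C)(C)C)cc12 | intermediate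
35 | [6-(tert-butoxy)-9-methoxy-2-(methoxymethoxy)-1,7-dimethylphenanthren-3-yl]lithium | COCOc1c([Li])cc2c(c1C)cc(OC)c1cc(C)c(OC(C)(C)C)cc12 | intermediate
36 | 3-bromo-6-(tert-butoxy)-9-methoxy-2-(methoxymethoxy)-1,7-dimethylphenanthrene | COCOc1c(Br)cc2c(c1C)cc(OC)c1cc(C)c(OC(C)(C)C)cc12 | intermediate
37 | (4S)-4-{[6-(tert-butoxy)-9-methoxy-2-(methoxymethoxy)-1,7-dimethylphenanthren-3-yl]oxy}-3,3,6-trimethoxy-1,1,7-trimethyl-2-oxo-1,2,3,4-tetrahydrophenanthren-9-yl pivalate | COc1cc2c3c(cc(OC(=O)C(C)(C)C)c2cc1C)C(C)(C)C(=O)C(OC)(OC)[C@H]3Oc1cc2c(c(C)c1OCOC)cc(OC)c1cc(C)c(OC(C)(C)C)cc12 | intermediate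
38 | (4S)-4-[(2,6-dihydroxy-9-methoxy-1,7-dimethylphenanthren-3-yl)oxy]-3,3,6-trimethoxy-1,1,7-trimethyl-2-oxo-1,2,3,4-tetrahydrophenanthren-9-yl pivalate | COc1cc2c3c(cc(OC(=O)C(C)(C)C)c2cc1C)C(C)(C)C(=O)C(OC)(OC)[C@H]3Oc1cc2c(c(C)c1O)cc(OC)c1cc(C)c(O)cc12 | intermediate
39 | actephilol C 9-O-pivalate, (3S,4S): cis-fused dioxane with O2' on C3 (which keeps one OMe) and O3' on C4, 6'-OH free | COc1cc2c3c(cc(OC(=O)C(C)(C)C)c2cc1C)C(C)(C)C(=O)[C@@]1(OC)Oc2c(cc4c(cc(OC)c5cc(C)c(O)cc54)c2C)O[C@@H]31 | intermediate
40 | actephilol C, (3S,4S) | COc1cc2c3c(cc(O)c2cc1C)C(C)(C)C(=O)[C@@]1(OC)Oc2c(cc4c(cc(OC)c5cc(C)c(O)cc54)c2C)O[C@@H]31 | target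

**Step count and risks**
Total: 26 steps (upper naphthalene 7, dione 3, lower phenanthrene 8, key step and end game 8). Longest linear sequence: 15 steps (steps 1–7, 11–15, 24–26).

Steps most likely to fail:

1. Step 11. The delocalised, weakly basic cyclobutenolate may add to the aryne through oxygen or too slowly, so that the aryne is lost to fluoride or solvent before C–C insertion. Fallback: from 11, the established acyl-alkylation of the same aryne with an acyclic β-keto ester, methyl 4,4-dimethoxy-3-oxobutanoate (CsF, MeCN, 80 °C), should give methyl 2-[1-(2,2-dimethoxyacetyl)-7-methoxy-4-(methoxymethoxy)-6-methylnaphthalen-2-yl]acetate F1 with the same two aryl–carbon bonds in place. A Dieckmann-type Claisen closure of the acetal-bearing enolate onto the ester (LiN(SiMe3)2 or KOt-Bu, THF) then forms the C2–C3 bond and comes back to the route at 19.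

2. Step 24. Reductive elimination from the hindered, electron-rich arylpalladium alkoxide may be slow, leaving room for β-hydride elimination back to the C4 ketone or for base-induced retro-aldol opening of the β-hydroxy ketone, which would erode the configuration at C4. Fallback: from 34, lithiation as in step 23 followed by B(OMe)3 and aqueous KHF2 should give potassium [6-(tert-butoxy)-9-methoxy-2-(methoxymethoxy)-1,7-dimethylphenanthren-3-yl]trifluoroborate F2. Copper-catalysed oxidative etherification of alcohol 23 with it (Chan–Lam type; Cu(OAc)2, DMAP, 4 Å MS, O2, CH2Cl2, rt) forms the same C4–O3' bond at room temperature without strong base and comes back to the route at 37.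

3. Step 25. Ionisation of the α-keto ketal at C3 may be sluggish, so that prolonged strong acid opens the benzylic C4–O bond with loss of configuration or gives the wrong ring fusion. Fallback: from 37, the HCl treatment alone gives diphenol 38, which is isolated and silylated with (Me3Si)2NH to (4S)-4-{[9-methoxy-1,7-dimethyl-2,6-bis(trimethylsilyloxy)phenanthren-3-yl]oxy}-3,3,6-trimethoxy-1,1,7-trimethyl-2-oxo-1,2,3,4-tetrahydrophenanthren-9-yl pivalate F3. Catalytic Me3SiOTf in CH2Cl2 at −78 °C then closes the dioxane by silyl-transfer ketal exchange with loss of MeOSiMe3, under aprotic conditions and at low temperature; aqueous work-up frees the 6'-OH and comes back to the route at 39.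

**Further compounds**
F1 | step 11 | methyl 2-[1-(2,2-dimethoxyacetyl)-7-methoxy-4-(methoxymethoxy)-6-methylnaphthalen-2-yl]acetate | COC(=O)Cc1cc(OCOC)c2cc(C)c(OC)cc2c1C(=O)C(OC)OC
F2 | step 24 | potassium [6-(tert-butoxy)-9-methoxy-2-(methoxymethoxy)-1,7-dimethylphenanthren-3-yl]trifluoroborate | [K+].F[B-](F)(F)c1cc2c(c(C)c1OCOC)cc(OC)c1cc(C)c(OC(C)(C)C)cc12
F3 | step 25 | (4S)-4-{[9-methoxy-1,7-dimethyl-2,6-bis(trimethylsilyloxy)phenanthren-3-yl]oxy}-3,3,6-trimethoxy-1,1,7-trimethyl-2-oxo-1,2,3,4-tetrahydrophenanthren-9-yl pivalate | COc1cc2c3c(cc(OC(=O)C(C)(C)C)c2cc1C)C(C)(C)C(=O)C(OC)(OC)[C@H]3Oc1cc2c(c(C)c1O[Si](C)(C)C)cc(OC)c1cc(C)c(O[Si](C)(C)C)cc12
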